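## Structural features

The target is a C20 prenylated guaiane acetate. Its core is a trans-fused 1,3a,4,5,6,7,8,8a-octahydroazulene: ring A is the cyclopentene C1–C2=C3–C3a–C8a and ring B the cycloheptane C3a–C4–C5–C6–C7–C8–C8a. The core carries a 3-methyl group, an 8-methylidene group, a free secondary hydroxyl at C4 and, at C5, a 2,2,5-trisubstituted oxolane (ring C). In ring C, C2′ is the quaternary carbon bonded to C5 and to a methyl group, and C5′ carries the 2-acetoxypropan-2-yl group.

There are six stereocentres. C8a(R), C3a(S), C4(S) and C5(R) are contiguous, C5 is bonded to the quaternary C2′(S), and C5′(R) is remote. H-3a and H-8a are trans; the 4-OH, the C5 oxolanyl group and H-3a lie on one face.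

C3a is both allylic to C2=C3 and α to C4, so at the ketone oxidation level it epimerises or conjugates under base. The 8-methylidene group can move into ring B under acid. The tertiary acetate has to be installed while the C4 oxygen is not a free hydroxyl.

The real difficulty is threefold: the trans-fused seven-membered ring with four contiguous stereocentres, the deconjugated position of C2=C3 next to C3a, and the C5–C2′ bond to a fully substituted carbinol carbon that simple 1,2-induction cannot set.

The feature exploited is the array C4(O)–C3a(H)–C3(CH3)=C2–C1–C8a(H)–C8(=CH2)–C7. This is (R)-carvone whose carbonyl carbon has been pushed out of the six-membered ring. The ten carbons C1, C2, C3, 3-CH3, C3a, C4, C7, C8, 8-CH2 and C8a map onto carvone; the other ten (C5, C6 and ring C with its side chain) map onto (S)-linalool.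

The key step uses this mapping. A linalool-derived alkenyl metal adds to the carvone carbonyl (C4–C5 bond). A semipinacol 1,2-shift of the alkenyl carbon C3 from C4 to C3a then contracts the carvone ring to ring A, sets C3a by inversion and leaves C2=C3 out of conjugation.

## Logic of the disconnections

**18 from 17.** The C4–H bond is cut, taking the carbinol back to the ketone. The C4 configuration should follow from hydride delivery anti to the C5 substituent, and the acetate is already in place. One stereocentre is removed. The forward step needs a non-basic hydride that spares the acetate and does not enolise towards C3a.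

**17 from 16.** The acetyl C–O bond at the tertiary oxygen is cut. The tertiary hydroxyl has to be free (as an alkoxide) in the organometallic step, and acetylation at the ketone stage avoids any competition with a secondary hydroxyl. The forward step must acylate a tertiary alcohol without touching the α-centres of the ketone.

**16 from 14.** The C6–C7 bond of ring B is cut. An allylsilane attacking the β-carbon of an α-substituted vinyl ketone closes the seven-membered ring, and loss of silicon places the alkene exocyclic at C8. C5 is set on protonation of the enolate. The bicyclic core simplifies to ring A carrying two trans arms. The forward step demands that the allylsilane outcompetes the ring alkene and that the Lewis acid also scavenges the hydroxyl proton.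

**14 from 6 and 11 (key).** The C4–C5 bond and the ring A bond C3–C3a are cut, and the C3–C4 bond of a six-membered ring is restored. This separates the molecule into two ten-carbon halves. C3a becomes an α′-oxygenated carbon that enolate chemistry can set, and the cyclopentene with its deconjugated alkene never has to be made directly. The forward step demands 1,2-addition of a hindered alkenyl metal to an α-sulfonyloxy enone without enolisation. It also needs a mesylate held equatorial and antiperiplanar to the migrating ring bond.

**6 from 5 from 3.** The S–O bond and then the C–O bond at the future C3a are cut. The kinetic α′-enolate of the enone is oxidised anti to the neighbouring arm, giving the trans relationship that the inversion in the key step needs. The forward step demands trans selectivity and an allylsilane that is inert to base and oxidant.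

**3 from 2 from 1.** The C–Si bond and then the C–Cl bond at the allylic methyl carbon are cut. In 1 the isopropenyl group is the only electron-rich alkene, because the ring alkene is deactivated as an enone. This is why the allylic functionalisation is done first.

**11 from 9.** The C–Br bond at the future C5 is cut. The vinyl group of 9 is converted into a 1-bromoalkene by bromination and regioselective dehydrobromination. The oxygen on the neighbouring quaternary carbon directs the elimination.

**9 from 7.** The O–C5′ bond of ring C is cut, giving an epoxy alcohol and then 7. C2′ comes from the chiral pool. C5′ comes from a catalyst-controlled epoxidation followed by 5-exo opening with inversion.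

## Other disconnections considered

**Alternative 1:** (the first that comes to mind) Ring C is built last on a finished hydroazulene. The cuts are C2′–C3′ and O–C5′. In the forward direction a homoprenyl Grignard reagent adds to the C5 methyl ketone A1, giving the tertiary alcohol A2, which is epoxidised and cyclised 5-exo. The chosen plan is preferred for three reasons. First, C2′ in A2 would depend on 1,2-induction from C5 in a β-silyloxy ketone, where chelation and Felkin control point in opposite directions. Second, A1 is a β-silyloxy ketone with an epimerisable C5 that can eliminate. Third, A1 needs its own enantioselective synthesis of all four ring stereocentres, whereas the chosen plan takes C2′ and C8a from the chiral pool.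

**Alternative 2:** A decalin is rearranged to the hydroazulene. The cut is the ring-fusion bond C3a–C8a, with C3a reconnected to C8. In the forward direction the cis-fused decalin hydroxy mesylate A3 undergoes a pinacol-type shift of C3a from C8 to C8a with inversion, giving the C8 ketone A4, which is then methylenated. The stereochemical course is dependable, but A3 carries five contiguous cis stereocentres and the complete oxolane on a six-membered ring. It would take a long linear sequence with no convergence. The methylenation would also act next to the epimerisable C8a. The chosen plan uses the same type of 1,2-shift on a substrate that is four steps from a commercial terpene.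

**Alternative 3:** A De Mayo two-carbon ring expansion. The cuts are C4–C5 and C6–C7 in one operation. In the forward direction the enol of the cis-fused bicyclic dione A5 undergoes [2+2] photocycloaddition with the vinyl group of 9, and retro-aldol cleavage gives the cycloheptanedione A6. This route is very direct, but the two carbonyls of A5 enolise without bias, so two regioisomeric series are expected. Head-to-tail orientation is weakly defined for an alkyl-substituted alkene, and A5 is a β,γ-unsaturated ketone with its own photochemistry. In A6 the centres C3a, C5 and C8a are all epimerisable, so the sense of the ring relative to ring C is not controlled. A selective mono-methylenation would still be required.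

Key step: step 7

Assumption: (S)-(+)-linalool of high enantiomeric purity is taken as a purchasable chiral-pool material; the L-fructose-derived Shi ketone is used only as a catalyst.

## Route

Step 1
Reactants: 1 (R)-(−)-carvone, (5R)-2-methyl-5-(prop-1-en-2-yl)cyclohex-2-en-1-one
Product: 2 (5R)-5-(3-chloroprop-1-en-2-yl)-2-methylcyclohex-2-en-1-one
Conditions: Ca(OCl)2, CO2 (solid), CH2Cl2/H2O, 0 °C
Reagents that add atoms: calcium hypochlorite, [Ca+2].[O-]Cl.[O-]Cl
Why: Ene-type allylic chlorination by hypochlorous acid made in the flask; only the electron-rich 1,1-disubstituted alkene reacts because the ring alkene is an enone, and the stereocentre is not touched.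

Step 2
Reactants: 2 (5R)-5-(3-chloroprop-1-en-2-yl)-2-methylcyclohex-2-en-1-one
Product: 3 (5R)-2-methyl-5-[3-(trimethylsilyl)prop-1-en-2-yl]cyclohex-2-en-1-one
Conditions: Me3SiSiMe3, Pd(dba)2 (5 mol %), LiCl, DMF, 50 °C
Reagents that add atoms: hexamethyldisilane, C[Si](C)(C)[Si](C)(C)C
Why: Palladium-catalysed silylation of an allylic chloride with a disilane (oxidative addition to zerovalent palladium, Si–Si transmetalation, reductive elimination); both allyl termini are CH2, so either regiochemical mode gives the same allylsilane, and the enone is inert.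

Step 3
Reactants: 3 (5R)-2-methyl-5-[3-(trimethylsilyl)prop-1-en-2-yl]cyclohex-2-en-1-one
Product: 5 (5S,6S)-6-hydroxy-2-methyl-5-[3-(trimethylsilyl)prop-1-en-2-yl]cyclohex-2-en-1-one, via potassium dienolate 4 (not isolated)
Conditions: KN(SiMe3)2, THF, −78 °C; 2-(phenylsulfonyl)-3-phenyloxaziridine, −78 °C; aq. NH4Cl
Reagents that add atoms: 2-(phenylsulfonyl)-3-phenyloxaziridine, O=S(=O)(c1ccccc1)N1OC1c1ccccc1
Why: Kinetic α′-deprotonation gives the cross-conjugated dienolate, which is hydroxylated by the oxaziridine (enolate oxidation) anti to the neighbouring C5 arm; the trans, diequatorial ketol is also the more stable epimer, so the new stereocentre is set by 1,2-induction.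

Step 4
Reactants: 5 (5S,6S)-6-hydroxy-2-methyl-5-[3-(trimethylsilyl)prop-1-en-2-yl]cyclohex-2-en-1-one
Product: 6 (1S,6S)-3-methyl-2-oxo-6-[3-(trimethylsilyl)prop-1-en-2-yl]cyclohex-3-en-1-yl methanesulfonate
Conditions: MsCl, Et3N, CH2Cl2, −20 °C
Reagents that add atoms: methanesulfonyl chloride, CS(=O)(=O)Cl
Why: O-sulfonylation of the secondary ketol; only an O–S bond is formed, so the configuration is retained and the leaving group for the key step is in place.

Step 5
Reactants: 7 (S)-(+)-linalool, (3S)-3,7-dimethylocta-1,6-dien-3-ol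
Product: 9 2-[(2R,5S)-5-ethenyl-5-methyloxolan-2-yl]propan-2-ol, via epoxy alcohol 8 (not isolated)
Conditions: L-fructose-derived Shi ketone (30 mol %), KHSO5 (Oxone), K2CO3, Bu4NHSO4, MeCN/CH2(OMe)2/aq. Na2B4O7 buffer, 0 °C; then CSA (cat.), CH2Cl2, 0 °C
Reagents that add atoms: potassium peroxymonosulfate, [K+].[O-]S(=O)(=O)OO
Why: Shi epoxidation is catalyst-controlled at the trisubstituted alkene (the vinyl group is inert) and should give the (S)-epoxide; acid then triggers 5-exo-tet opening by the tertiary hydroxyl with inversion, which sets C5′ as R, cis to the vinyl group. C2′ is the untouched linalool stereocentre.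

Step 6
Reactants: 9 2-[(2R,5S)-5-ethenyl-5-methyloxolan-2-yl]propan-2-ol
Product: 11 2-[(2R,5S)-5-(1-bromoethenyl)-5-methyloxolan-2-yl]propan-2-ol, via vicinal dibromide 10 (not isolated)
Conditions: Br2, CH2Cl2, −78 °C; then DBU, DMF, 60 °C
Reagents that add atoms: bromine, BrBr
Why: Bromine addition followed by E2 dehydrobromination; the C–H on the bromine-bearing carbon next to the oxygenated quaternary centre is the more acidic, so the 2-bromo-1-alkene should form (known regioselectivity for vicinal dibromides flanked by an oxygen function). No stereocentre is involved.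

Step 7
Reactants: 6 (1S,6S)-3-methyl-2-oxo-6-[3-(trimethylsilyl)prop-1-en-2-yl]cyclohex-3-en-1-yl methanesulfonate; 11 2-[(2R,5S)-5-(1-bromoethenyl)-5-methyloxolan-2-yl]propan-2-ol
Product: 14 1-[(1S,5R)-2-methyl-5-[3-(trimethylsilyl)prop-1-en-2-yl]cyclopent-2-en-1-yl]-2-[(2S,5R)-5-(2-hydroxypropan-2-yl)-2-methyloxolan-2-yl]prop-2-en-1-one, via alkenyllithium alkoxide 12 (not isolated), via tertiary alkoxide adduct 13 (not isolated)
Conditions: 11, MeLi (1 equiv) then t-BuLi (2 equiv), THF, −78 °C; CeCl3, −78 °C; 6, −78 °C; then Et3Al (3 equiv), −78 → 0 °C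
Reagents that add atoms: none
Why: Deprotonation of the hydroxyl of 11, bromine–lithium exchange and transmetalation with CeCl3 give a weakly basic alkenyl nucleophile that should add 1,2 to the enone carbonyl of 6 (the future C4), making the C4–C5 bond without enolising the α-sulfonyloxy ketone. In the tertiary alkoxide 13 the mesylate is equatorial and trans to the equatorial allylsilane arm, so the ring bond from the carbinol carbon to the alkenyl carbon (future C3) is antiperiplanar to the C–OMs bond. Et3Al binds the alkoxide and assists departure of the sulfonate while the alkenyl carbon C3 shifts from C4 to C3a in a concerted semipinacol 1,2-shift, the alkoxide becoming the C4 ketone. The closest known reaction types are the organoaluminium-promoted pinacol-type rearrangement of β-mesyloxy alcohols with 1,2-alkenyl migration and the classical ring contraction of 2-sulfonyloxycyclohexanols to acylcyclopentanes. Ring A is therefore not closed by an exo or endo cyclisation but by contraction of the six-membered ring through a suprafacial 1,2-shift with backside attack at the migration terminus. The new stereocentre C3a is set by inversion at the mesylate-bearing carbon, which converts the trans relationship in 6 into the trans relationship of the acyl group and the C8a arm; C8a is the original carvone stereocentre. The step needs migration of the ring alkenyl bond in preference to the exocyclic alkenyl group, epoxide closure or enolisation. This is secured because only the ring bond is anti to the equatorial mesylate (oxygen and the exocyclic alkenyl group are gauche). The C2=C3 alkene stays deconjugated because C3a never passes through an enolate.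

Step 8
Reactants: 14 1-[(1S,5R)-2-methyl-5-[3-(trimethylsilyl)prop-1-en-2-yl]cyclopent-2-en-1-yl]-2-[(2S,5R)-5-(2-hydroxypropan-2-yl)-2-methyloxolan-2-yl]prop-2-en-1-one
Product: 16 (3aS,5S,8aR)-5-[(2S,5R)-5-(2-hydroxypropan-2-yl)-2-methyloxolan-2-yl]-3-methyl-8-methylidene-3a,5,6,7,8,8a-hexahydroazulen-4(1H)-one, via aluminium enolate 15 (not isolated)
Conditions: EtAlCl2 (2.5 equiv), CH2Cl2, −78 → −30 °C; aq. NaHCO3
Reagents that add atoms: none
Why: Intramolecular Hosomi–Sakurai conjugate addition: EtAlCl2 (which also removes the hydroxyl proton as ethane) activates the enone, the allylsilane terminus attacks the unsubstituted β-carbon C6 and closes ring B in the 7-endo mode (1,2-addition would require a trans-fused bicyclo[3.3.0]octane), and loss of silicon fixes the alkene as the exocyclic C8 methylidene. The trans arms on ring A give the trans ring fusion. C5 is set on protonation of enolate 15: in the ring B chair that the trans fusion allows, axial protonation anti to the axial H-3a places the oxolanyl group equatorial and cis to H-3a, which should also be the more stable epimer.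

Step 9
Reactants: 16 (3aS,5S,8aR)-5-[(2S,5R)-5-(2-hydroxypropan-2-yl)-2-methyloxolan-2-yl]-3-methyl-8-methylidene-3a,5,6,7,8,8a-hexahydroazulen-4(1H)-one
Product: 17 2-[(2R,5S)-5-methyl-5-[(3aS,5S,8aR)-3-methyl-8-methylidene-4-oxo-1,3a,4,5,6,7,8,8a-octahydroazulen-5-yl]oxolan-2-yl]propan-2-yl acetate
Conditions: Ac2O, Sc(OTf)3 (1 mol %), MeCN, −20 °C
Reagents that add atoms: acetic anhydride, CC(=O)OC(C)=O
Why: Lewis-acid-catalysed acylation of a tertiary alcohol at low temperature; at the ketone stage no secondary hydroxyl competes, and the mildly acidic, base-free conditions should leave C3a, C5 and the exocyclic alkene alone.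

Step 10
Reactants: 17 2-[(2R,5S)-5-methyl-5-[(3aS,5S,8aR)-3-methyl-8-methylidene-4-oxo-1,3a,4,5,6,7,8,8a-octahydroazulen-5-yl]oxolan-2-yl]propan-2-yl acetate
Product: 18 2-[(2R,5S)-5-[(3aS,4S,5R,8aR)-4-hydroxy-3-methyl-8-methylidene-1,3a,4,5,6,7,8,8a-octahydroazulen-5-yl]-5-methyloxolan-2-yl]propan-2-yl acetate (target, CNP0302132.4)
Conditions: NaBH4, CeCl3·7H2O, MeOH, −40 °C
Reagents that add atoms: none
Why: Luche reduction is non-basic, so C3a is not enolised and the tertiary acetate survives. Hydride should add to C4 anti to the flanking C5 oxolanyl group and anti to the axial C3a–H bond (axial attack), giving the equatorial (4S) alcohol cis to the C5 substituent and to H-3a.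

## Compound list

1 | (R)-(−)-carvone, (5R)-2-methyl-5-(prop-1-en-2-yl)cyclohex-2-en-1-one | CC1=CC[C@@H](C(C)=C)CC1=O | starting material
2 | (5R)-5-(3-chloroprop-1-en-2-yl)-2-methylcyclohex-2-en-1-one | CC1=CC[C@@H](C(=C)CCl)CC1=O | intermediate
3 | (5R)-2-methyl-5-[3-(trimethylsilyl)prop-1-en-2-yl]cyclohex-2-en-1-one | CC1=CC[C@@H](C(=C)C[Si](C)(C)C)CC1=O | intermediate
4 | potassium cross-conjugated dienolate of 3 (α′-enolate) | CC1=CC[C@@H](C(=C)C[Si](C)(C)C)C=C1[O-].[K+] | intermediate
5 | (5S,6S)-6-hydroxy-2-methyl-5-[3-(trimethylsilyl)prop-1-en-2-yl]cyclohex-2-en-1-one (trans) | CC1=CC[C@@H](C(=C)C[Si](C)(C)C)[C@H](O)C1=O | intermediate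
6 | (1S,6S)-3-methyl-2-oxo-6-[3-(trimethylsilyl)prop-1-en-2-yl]cyclohex-3-en-1-yl methanesulfonate | CC1=CC[C@@H](C(=C)C[Si](C)(C)C)[C@H](OS(C)(=O)=O)C1=O | intermediate
7 | (S)-(+)-linalool, (3S)-3,7-dimethylocta-1,6-dien-3-ol | C=C[C@@](C)(O)CCC=C(C)C | starting material
8 | (3S)-5-[(2S)-3,3-dimethyloxiran-2-yl]-3-methylpent-1-en-3-ol | C=C[C@@](C)(O)CC[C@@H]1OC1(C)C | intermediate
9 | 2-[(2R,5S)-5-ethenyl-5-methyloxolan-2-yl]propan-2-ol (cis-furanoid linalool oxide) | C=C[C@]1(C)CC[C@H](C(C)(C)O)O1 | intermediate
10 | 2-[(2R,5S)-5-(1,2-dibromoethyl)-5-methyloxolan-2-yl]propan-2-ol (both epimers at the CHBr carbon) | BrCC(Br)[C@]1(C)CC[C@H](C(C)(C)O)O1 | intermediate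
11 | 2-[(2R,5S)-5-(1-bromoethenyl)-5-methyloxolan-2-yl]propan-2-ol | C=C(Br)[C@]1(C)CC[C@H](C(C)(C)O)O1 | intermediate
12 | lithium 2-[(2R,5S)-5-(1-lithioethenyl)-5-methyloxolan-2-yl]propan-2-olate (transmetalated with CeCl3 before use) | [Li]C(=C)[C@]1(C)CC[C@H](C(C)(C)O[Li])O1 | intermediate
13 | (1S,6S)-2-hydroxy-2-{1-[(2S,5R)-5-(2-hydroxypropan-2-yl)-2-methyloxolan-2-yl]ethenyl}-3-methyl-6-[3-(trimethylsilyl)prop-1-en-2-yl]cyclohex-3-en-1-yl methanesulfonate, present as its metal dialkoxide (carbinol configuration not defined) | CC1=CC[C@@H](C(=C)C[Si](C)(C)C)[C@H](OS(C)(=O)=O)C1(O)C(=C)[C@]2(C)CC[C@H](C(C)(C)O)O2 | intermediate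
14 | 1-[(1S,5R)-2-methyl-5-[3-(trimethylsilyl)prop-1-en-2-yl]cyclopent-2-en-1-yl]-2-[(2S,5R)-5-(2-hydroxypropan-2-yl)-2-methyloxolan-2-yl]prop-2-en-1-one | C=C(C(=O)[C@@H]1C(C)=CC[C@H]1C(=C)C[Si](C)(C)C)[C@]2(C)CC[C@H](C(C)(C)O)O2 | intermediate
15 | aluminium enolate of 16 (C4=C5), drawn as the enol | C=C1CCC([C@]2(C)CC[C@H](C(C)(C)O)O2)=C(O)[C@@H]2C(C)=CC[C@@H]12 | intermediate
16 | (3aS,5S,8aR)-5-[(2S,5R)-5-(2-hydroxypropan-2-yl)-2-methyloxolan-2-yl]-3-methyl-8-methylidene-3a,5,6,7,8,8a-hexahydroazulen-4(1H)-one | C=C1CC[C@@H]([C@]2(C)CC[C@H](C(C)(C)O)O2)C(=O)[C@@H]2C(C)=CC[C@@H]12 | intermediate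
17 | 2-[(2R,5S)-5-methyl-5-[(3aS,5S,8aR)-3-methyl-8-methylidene-4-oxo-1,3a,4,5,6,7,8,8a-octahydroazulen-5-yl]oxolan-2-yl]propan-2-yl acetate | C=C1CC[C@@H]([C@]2(C)CC[C@H](C(C)(C)OC(C)=O)O2)C(=O)[C@@H]2C(C)=CC[C@@H]12 | intermediate
18 | 2-[(2R,5S)-5-[(3aS,4S,5R,8aR)-4-hydroxy-3-methyl-8-methylidene-1,3a,4,5,6,7,8,8a-octahydroazulen-5-yl]-5-methyloxolan-2-yl]propan-2-yl acetate | C=C1CC[C@@H]([C@]2(C)CC[C@H](C(C)(C)OC(C)=O)O2)[C@@H](O)[C@@H]2C(C)=CC[C@@H]12 | target

## Step count and least certain steps

Total step count: 10. Longest linear sequence: 8 (steps 1, 2, 3, 4, 7, 8, 9, 10); the second branch (steps 5, 6) joins at step 7.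

**Step 7 (key step).** The most likely failures are enolisation of the α-sulfonyloxy ketone, or no addition at all, because both the carbonyl and the alkenyl nucleophile are hindered. A ring flip that puts the mesylate axial would lead to epoxide closure or migration of the exocyclic alkenyl group.

The fallback separates the rearrangement from the fragment union and sets out from 6 and 11. Compound 6 is reduced 1,2 with i-Bu2AlH at −78 °C, and the resulting aluminium alkoxide is rearranged with Et3Al by the same 1,2-alkenyl shift. This gives (1S,5R)-2-methyl-5-[3-(trimethylsilyl)prop-1-en-2-yl]cyclopent-2-ene-1-carbaldehyde F1. F1 is coupled with 11 in a Nozaki–Hiyama–Kishi reaction (CrCl2, NiCl2 cat., DMF), which tolerates the free hydroxyl. The product is the allylic alcohol 1-[(1S,5R)-2-methyl-5-[3-(trimethylsilyl)prop-1-en-2-yl]cyclopent-2-en-1-yl]-2-[(2S,5R)-5-(2-hydroxypropan-2-yl)-2-methyloxolan-2-yl]prop-2-en-1-ol F2 as a carbinol mixture. Buffered Dess–Martin oxidation returns to the route at 14.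

**Step 8.** The allylsilane may be lost by protodesilylation. The ring alkene C2=C3 may compete as the nucleophile. Protonation of the enolate may show poor facial selectivity at C5.

The fallback closes ring B by olefin metathesis and sets out from 14. Conjugate addition of (CH2=CH)2CuLi to 14 gives 1-[(1S,5R)-2-methyl-5-[3-(trimethylsilyl)prop-1-en-2-yl]cyclopent-2-en-1-yl]-2-[(2S,5R)-5-(2-hydroxypropan-2-yl)-2-methyloxolan-2-yl]pent-4-en-1-one F3. Ring-closing metathesis with the second-generation Grubbs catalyst joins the new allyl group to the 1,1-disubstituted alkene of the allylsilane. This gives (3aS,8aR)-5-[(2S,5R)-5-(2-hydroxypropan-2-yl)-2-methyloxolan-2-yl]-3-methyl-8-[(trimethylsilyl)methyl]-3a,5,6,8a-tetrahydroazulen-4(1H)-one F4. Protodesilylation with CF3CO2H in CH2Cl2 at 0 °C (SE2′) moves the alkene to the exocyclic position. C5, being α to the ketone, should settle in the equatorial configuration, and the route is rejoined at 16.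

**Step 6.** Dehydrobromination may take the other regiochemical course and give the 1-bromoalkene. The tertiary hydroxyl may also capture the bromonium ion.

The fallback builds the bromoalkene from an alkyne and sets out from 9. Ozonolysis (O3, then Me2S) gives (2S,5R)-5-(2-hydroxypropan-2-yl)-2-methyloxolane-2-carbaldehyde F5, which is in equilibrium with its bicyclic lactol. Homologation with dimethyl (1-diazo-2-oxopropyl)phosphonate and K2CO3 in MeOH gives 2-[(2R,5S)-5-ethynyl-5-methyloxolan-2-yl]propan-2-ol F6. Markovnikov bromoboration with B-bromo-9-borabicyclo[3.3.1]nonane followed by AcOH returns to the route at 11.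

**Step 10.** Hydride delivery may show poor facial selectivity if ring B does not adopt the expected chair.

The fallback inverts the unwanted alcohol and sets out from 17. Should the reduction deliver mainly 2-[(2R,5S)-5-[(3aS,4R,5R,8aR)-4-hydroxy-3-methyl-8-methylidene-1,3a,4,5,6,7,8,8a-octahydroazulen-5-yl]-5-methyloxolan-2-yl]propan-2-yl acetate F7, a Mitsunobu reaction with 4-nitrobenzoic acid, PPh3 and diisopropyl azodicarboxylate gives the inverted ester (3aS,4S,5R,8aR)-5-[(2S,5R)-5-(2-acetoxypropan-2-yl)-2-methyloxolan-2-yl]-3-methyl-8-methylidene-1,3a,4,5,6,7,8,8a-octahydroazulen-4-yl 4-nitrobenzoate F8. Methanolysis with K2CO3 in MeOH at 0 °C cleaves the secondary aryl ester faster than the tertiary acetate and arrives at 18.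

## Further compounds

F1 | step 7 | (1S,5R)-2-methyl-5-[3-(trimethylsilyl)prop-1-en-2-yl]cyclopent-2-ene-1-carbaldehyde | O=C[C@@H]1C(C)=CC[C@H]1C(=C)C[Si](C)(C)C
F2 | step 7 | 1-[(1S,5R)-2-methyl-5-[3-(trimethylsilyl)prop-1-en-2-yl]cyclopent-2-en-1-yl]-2-[(2S,5R)-5-(2-hydroxypropan-2-yl)-2-methyloxolan-2-yl]prop-2-en-1-ol (carbinol epimers) | C=C(C(O)[C@@H]1C(C)=CC[C@H]1C(=C)C[Si](C)(C)C)[C@]2(C)CC[C@H](C(C)(C)O)O2
F3 | step 8 | 1-[(1S,5R)-2-methyl-5-[3-(trimethylsilyl)prop-1-en-2-yl]cyclopent-2-en-1-yl]-2-[(2S,5R)-5-(2-hydroxypropan-2-yl)-2-methyloxolan-2-yl]pent-4-en-1-one (C2 epimers) | C=CCC(C(=O)[C@@H]1C(C)=CC[C@H]1C(=C)C[Si](C)(C)C)[C@]2(C)CC[C@H](C(C)(C)O)O2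
F4 | step 8 | (3aS,8aR)-5-[(2S,5R)-5-(2-hydroxypropan-2-yl)-2-methyloxolan-2-yl]-3-methyl-8-[(trimethylsilyl)methyl]-3a,5,6,8a-tetrahydroazulen-4(1H)-one (C5 epimers) | C[Si](C)(C)CC1=CCC([C@]2(C)CC[C@H](C(C)(C)O)O2)C(=O)[C@@H]2C(C)=CC[C@@H]12
F5 | step 6 | (2S,5R)-5-(2-hydroxypropan-2-yl)-2-methyloxolane-2-carbaldehyde | O=C[C@]1(C)CC[C@H](C(C)(C)O)O1
F6 | step 6 | 2-[(2R,5S)-5-ethynyl-5-methyloxolan-2-yl]propan-2-ol | C#C[C@]1(C)CC[C@H](C(C)(C)O)O1
F7 | step 10 | 2-[(2R,5S)-5-[(3aS,4R,5R,8aR)-4-hydroxy-3-methyl-8-methylidene-1,3a,4,5,6,7,8,8a-octahydroazulen-5-yl]-5-methyloxolan-2-yl]propan-2-yl acetate | C=C1CC[C@@H]([C@]2(C)CC[C@H](C(C)(C)OC(C)=O)O2)[C@H](O)[C@@H]2C(C)=CC[C@@H]12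
F8 | step 10 | (3aS,4S,5R,8aR)-5-[(2S,5R)-5-(2-acetoxypropan-2-yl)-2-methyloxolan-2-yl]-3-methyl-8-methylidene-1,3a,4,5,6,7,8,8a-octahydroazulen-4-yl 4-nitrobenzoate | C=C1CC[C@@H]([C@]2(C)CC[C@H](C(C)(C)OC(C)=O)O2)[C@@H](OC(=O)c3ccc(cc3)[N+](=O)[O-])[C@@H]2C(C)=CC[C@@H]12
A1 | alternative 1 | 1-[(3aS,4S,5R,8aR)-4-[tert-butyl(dimethyl)silyl]oxy-3-methyl-8-methylidene-1,3a,4,5,6,7,8,8a-octahydroazulen-5-yl]ethan-1-one | C=C1CC[C@@H](C(C)=O)[C@@H](O[Si](C)(C)C(C)(C)C)[C@@H]2C(C)=CC[C@@H]12
A2 | alternative 1 | (2S)-2-[(3aS,4S,5R,8aR)-4-[tert-butyl(dimethyl)silyl]oxy-3-methyl-8-methylidene-1,3a,4,5,6,7,8,8a-octahydroazulen-5-yl]-6-methylhept-5-en-2-ol | C=C1CC[C@@H]([C@@](C)(O)CCC=C(C)C)[C@@H](O[Si](C)(C)C(C)(C)C)[C@@H]2C(C)=CC[C@@H]12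
A3 | alternative 2 | cis-fused decalin hydroxy mesylate: ring-fusion hydroxyl, neighbouring mesyloxy group, ring-fusion hydrogen, silyloxy group and oxolanyl group all on one face | CS(=O)(=O)O[C@@H]1CC=C(C)[C@H]2[C@H](O[Si](C)(C)C(C)(C)C)[C@H]([C@]3(C)CC[C@H](C(C)(C)OC(C)=O)O3)CC[C@@]12O
A4 | alternative 2 | 2-[(2R,5S)-5-[(3aS,4S,5R,8aR)-4-[tert-butyl(dimethyl)silyl]oxy-3-methyl-8-oxo-1,3a,4,5,6,7,8,8a-octahydroazulen-5-yl]-5-methyloxolan-2-yl]propan-2-yl acetate | O=C1CC[C@@H]([C@]2(C)CC[C@H](C(C)(C)OC(C)=O)O2)[C@@H](O[Si](C)(C)C(C)(C)C)[C@@H]2C(C)=CC[C@@H]12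
A5 | alternative 3 | cis-6-methylbicyclo[3.3.0]oct-6-ene-2,4-dione (allylic ring-fusion carbon configured as C3a of the target) | O=C1CC(=O)[C@@H]2C(C)=CC[C@H]12
A6 | alternative 3 | cis-fused 5-[(2S,5R)-5-(2-hydroxypropan-2-yl)-2-methyloxolan-2-yl]-3-methyl-3a,5,6,7-tetrahydroazulene-4,8(1H,8aH)-dione (C5 epimers) | O=C1CCC([C@]2(C)CC[C@H](C(C)(C)O)O2)C(=O)[C@@H]2C(C)=CC[C@H]12
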